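The disconnection cuts ring C of the 5,7-dihydroxyflavanone unit (unit B, primed atoms) at O1'–C8a' and C4'–C4a'. These two bonds sit on neighbouring carbons of the phloroglucinol ring, so a 3,5-bis(benzyloxy)benzyne can supply C4a' and C8a' in one operation by inserting into the acyl–oxygen bond of a β-lactone that already holds O1', C2', C3' and C4'. The oxetan-2-one thereby grows by two atoms into the chroman-4-one. The precursor is a cis-4-aryl β-lactone bearing the complete, enantiopure 7-methoxyflavanone (unit A) on C3'. C2' comes from an Evans aldol and is not touched by the insertion.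

Key step: step 12

Remark: atoms of the 7-methoxy unit (unit A) are unprimed and those of the 5,7-dihydroxy unit (unit B) are primed; compounds 1, 5, 7, 10 and 15 are taken as commercial.
Remark: in step 3, (S)-t-BuPyOx is assumed, by analogy with carbocyclic enones, to give the 2R flavanone; if the sense proves opposite, the (R)-ligand is used.

Step 1
Reactants: 1 1-(2,6-dihydroxy-4-methoxyphenyl)ethan-1-one
Product: 2 1-[2-(benzyloxy)-6-hydroxy-4-methoxyphenyl]ethan-1-one
Conditions: BnBr (1.05 equiv), K2CO3, acetone, 56 °C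
Reagents that add atoms: benzyl bromide, BrCc1ccccc1
Why: Williamson etherification, which should stop after one benzylation because the remaining phenol is held in a hydrogen bond to the ketone.

Step 2
Reactants: 2 1-[2-(benzyloxy)-6-hydroxy-4-methoxyphenyl]ethan-1-one
Product: 4 5-(benzyloxy)-7-methoxy-4H-chromen-4-one, via enaminone 3 (not isolated)
Conditions: Me2NCH(OMe)2, toluene, 100 °C; then conc. HCl, CH2Cl2, 40 °C
Reagents that add atoms: N,N-dimethylformamide dimethyl acetal, COC(OC)N(C)C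
Why: Enaminone condensation at the acetyl methyl group followed by acid-promoted cyclocondensation (phenol addition and loss of dimethylamine), the standard chromone synthesis.

Step 3
Reactants: 4 5-(benzyloxy)-7-methoxy-4H-chromen-4-one; 5 (4-methoxyphenyl)boronic acid
Product: 6 (2R)-5-(benzyloxy)-7-methoxy-2-(4-methoxyphenyl)chroman-4-one
Conditions: Pd(OCOCF3)2 (5 mol%), (S)-t-BuPyOx (6 mol%), NH4PF6 (30 mol%), H2O (5 equiv), ClCH2CH2Cl, 60 °C
Reagents that add atoms: none
Why: Asymmetric conjugate addition of an arylboronic acid to a chromone, catalysed by a cationic divalent palladium pyridine-oxazoline complex whose ligand selects the face of C2=C3 and so sets C2 as R.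

Step 4
Reactants: 7 (4R)-4-benzyl-1,3-oxazolidin-2-one
Product: 8 (4R)-4-benzyl-3-(bromoacetyl)-1,3-oxazolidin-2-one
Conditions: n-BuLi, THF, −78 °C; then BrCH2COBr, −78 → 0 °C
Reagents that add atoms: bromoacetyl bromide, BrCC(Br)=O
Why: N-acylation of the lithiated oxazolidinone with an acid bromide, in which the stereocentre of the auxiliary is not involved.

Step 5
Reactants: 6 (2R)-5-(benzyloxy)-7-methoxy-2-(4-methoxyphenyl)chroman-4-one; 8 (4R)-4-benzyl-3-(bromoacetyl)-1,3-oxazolidin-2-one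
Product: 9 (4R)-4-benzyl-3-{[(2R,3S)-5-(benzyloxy)-7-methoxy-2-(4-methoxyphenyl)-4-oxochroman-3-yl]acetyl}-1,3-oxazolidin-2-one
Conditions: LiN(SiMe3)2 (1.05 equiv), THF, −78 °C; then 8, −78 → −40 °C
Reagents that add atoms: none
Why: Enolate alkylation by SN2 displacement on the α-bromo imide, with the electrophile approaching the enolate face anti to the C2 aryl group so that C3 is set as S (2,3-trans, also the thermodynamic arrangement).

Step 6
Reactants: 9 (4R)-4-benzyl-3-{[(2R,3S)-5-(benzyloxy)-7-methoxy-2-(4-methoxyphenyl)-4-oxochroman-3-yl]acetyl}-1,3-oxazolidin-2-one; 10 4-(benzyloxy)benzaldehyde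
Product: 11 (4R)-4-benzyl-3-{(2R,3R)-2-[(2R,3S)-5-(benzyloxy)-7-methoxy-2-(4-methoxyphenyl)-4-oxochroman-3-yl]-3-[4-(benzyloxy)phenyl]-3-hydroxypropanoyl}-1,3-oxazolidin-2-one
Conditions: n-Bu2BOTf (1.2 equiv), i-Pr2NEt (1.4 equiv), CH2Cl2, −78 → 0 °C; then 10, −78 → 0 °C; then pH 7 buffer, MeOH, H2O2, 0 °C
Reagents that add atoms: none
Why: Evans syn aldol through the Z boron enolate and a Zimmerman–Traxler transition state, in which the (R)-auxiliary sets C2' and C3' both as R, and soft enolisation is expected at the unhindered imide methylene and not at the tertiary C3–H beside the ketone.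

Step 7
Reactants: 11 (4R)-4-benzyl-3-{(2R,3R)-2-[(2R,3S)-5-(benzyloxy)-7-methoxy-2-(4-methoxyphenyl)-4-oxochroman-3-yl]-3-[4-(benzyloxy)phenyl]-3-hydroxypropanoyl}-1,3-oxazolidin-2-one
Product: 13 (2R,3R)-2-[(2R,3S)-5-(benzyloxy)-7-methoxy-2-(4-methoxyphenyl)-4-oxochroman-3-yl]-3-[4-(benzyloxy)phenyl]-3-hydroxypropanoic acid, via peroxy acid 12 (not isolated)
Conditions: LiOH, H2O2, THF/H2O (3:1), 0 °C; then Na2SO3 (aq); then HCl (aq) to pH 3
Reagents that add atoms: lithium hydroperoxide (from LiOH and H2O2), [Li+].[O-]O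
Why: Hydroperoxide cleavage of the N-acyl oxazolidinone at the exocyclic carbonyl followed by sulfite reduction of the peracid, a method mild enough to leave the aldol and flavanone stereocentres untouched.

Step 8
Reactants: 13 (2R,3R)-2-[(2R,3S)-5-(benzyloxy)-7-methoxy-2-(4-methoxyphenyl)-4-oxochroman-3-yl]-3-[4-(benzyloxy)phenyl]-3-hydroxypropanoic acid
Product: 14 (3R,4R)-3-[(2R,3S)-5-(benzyloxy)-7-methoxy-2-(4-methoxyphenyl)-4-oxochroman-3-yl]-4-[4-(benzyloxy)phenyl]oxetan-2-one
Conditions: PhSO2Cl (2 equiv), pyridine, 0 °C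
Reagents that add atoms: none
Why: β-Lactonisation by carboxyl activation as the mixed sulfonic anhydride and attack of the C2' hydroxyl on the acyl carbon, which retains both stereocentres and turns the syn acid into the cis lactone.

Step 9
Reactants: 15 3,5-bis(benzyloxy)phenol
Product: 16 3,5-bis(benzyloxy)phenyl isopropylcarbamate
Conditions: i-PrNCO, Et3N (0.2 equiv), CH2Cl2, 23 °C
Reagents that add atoms: isopropyl isocyanate, CC(C)N=C=O
Why: Carbamoylation of the phenol by addition to the isocyanate, which installs a directing group for ortho-lithiation that can later be removed under mild conditions.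

Step 10
Reactants: 16 3,5-bis(benzyloxy)phenyl isopropylcarbamate
Product: 19 3,5-bis(benzyloxy)-2-(trimethylsilyl)phenyl isopropylcarbamate, via N-silyl carbamate 17 (not isolated), via N-silyl C-silyl carbamate 18 (not isolated)
Conditions: t-BuMe2SiOTf, TMEDA, Et2O, 0 → 23 °C; then n-BuLi, TMEDA, −78 °C; then Me3SiCl, −78 → 23 °C; then NaHSO4 (aq)
Reagents that add atoms: chlorotrimethylsilane, C[Si](C)(C)Cl; tert-butyldimethylsilyl triflate, CC(C)(C)[Si](C)(C)OS(=O)(=O)C(F)(F)F (its silyl group stays only in 17 and 18)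
Why: Directed ortho-metalation of the N-silylated carbamate, with lithiation at the position flanked by the carbamate and a benzyloxy group, followed by C-silylation and loss of the N-silyl group on work-up.

Step 11
Reactants: 19 3,5-bis(benzyloxy)-2-(trimethylsilyl)phenyl isopropylcarbamate
Product: 21 3,5-bis(benzyloxy)-2-(trimethylsilyl)phenyl trifluoromethanesulfonate, via silyl phenol 20 (not isolated)
Conditions: DBU, Et2NH, MeCN, 40 °C; then PhNTf2, 23 °C
Reagents that add atoms: N-phenylbis(trifluoromethanesulfonimide), O=S(=O)(N(c1ccccc1)S(=O)(=O)C(F)(F)F)C(F)(F)F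
Why: E1cB cleavage of the secondary carbamate (the isocyanate is scavenged by diethylamine) and triflation of the phenoxide in the same flask, the usual end of an ortho-silylaryl triflate synthesis.

Step 12
Reactants: 14 (3R,4R)-3-[(2R,3S)-5-(benzyloxy)-7-methoxy-2-(4-methoxyphenyl)-4-oxochroman-3-yl]-4-[4-(benzyloxy)phenyl]oxetan-2-one; 21 3,5-bis(benzyloxy)-2-(trimethylsilyl)phenyl trifluoromethanesulfonate
Product: 23 (2R,3S,2'R,3'R)-5,5',7'-tris(benzyloxy)-2'-[4-(benzyloxy)phenyl]-7-methoxy-2-(4-methoxyphenyl)-[3,3'-bichromane]-4,4'-dione, via aryne 22 (not isolated)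
Conditions: CsF (4 equiv), MeCN, 0 → 23 °C
Reagents that add atoms: none
Why: Proposed new method: fluoride unmasks benzyne 22 from 21 and, as a hard nucleophile, should reversibly open the strained acyl–oxygen bond of 14 to a cesium C2'-alkoxide and acyl fluoride; the alkoxide adds to the aryne carbon remote from the 3-benzyloxy group, and the aryl anion, now ortho to that benzyloxy group, attacks the acyl fluoride and returns fluoride, so the two aryne carbons are inserted into the O1'–C4' bond and the oxetan-2-one becomes the chroman-4-one. The closest known reaction types are the two-atom ring expansion of cyclic ureas by aryne insertion into the N–C(O) bond, aryne insertion into the C–O bond of carboxylic acids, and the acyl-alkylation ring expansion of cyclic β-keto esters with arynes. After the intermolecular O-arylation, the six-membered ring closes by 6-exo-trig addition–elimination of the aryl anion on the acyl carbon. No new stereocentre is formed: C2' keeps its R configuration because the O1'–C2' bond is never broken, and C3' is carried through as the cis epimer. The step needs regioselective aryne capture, secured by the inductively withdrawing 3-benzyloxy group, which directs the nucleophile to the distal aryne carbon and so places the acyl group between O1' and the 5'-benzyloxy group; it also needs acyl–oxygen and not alkyl–oxygen cleavage, favoured by ring strain, the hard fluoride and a temperature low enough to suppress ionisation at the 4-alkoxybenzylic C2'.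

Step 13
Reactants: 23 (2R,3S,2'R,3'R)-5,5',7'-tris(benzyloxy)-2'-[4-(benzyloxy)phenyl]-7-methoxy-2-(4-methoxyphenyl)-[3,3'-bichromane]-4,4'-dione
Product: 24 (2R,3S,2'R,3'S)-5,5',7'-tris(benzyloxy)-2'-[4-(benzyloxy)phenyl]-7-methoxy-2-(4-methoxyphenyl)-[3,3'-bichromane]-4,4'-dione
Conditions: DBU (0.2 equiv), CH2Cl2, 23 °C
Reagents that add atoms: none
Why: Base-mediated epimerisation at C3' through the enolate, which should settle at the diequatorial 2',3'-trans arrangement (C3' S) while the non-enolisable C2 and C2' keep their configuration.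

Step 14
Reactants: 24 (2R,3S,2'R,3'S)-5,5',7'-tris(benzyloxy)-2'-[4-(benzyloxy)phenyl]-7-methoxy-2-(4-methoxyphenyl)-[3,3'-bichromane]-4,4'-dione
Product: 25 (2R,3S,2'R,3'S)-5,5',7'-trihydroxy-2'-(4-hydroxyphenyl)-7-methoxy-2-(4-methoxyphenyl)-[3,3'-bichromane]-4,4'-dione
Conditions: H2 (1 atm), Pd/C (10 wt% Pd), EtOAc/MeOH (1:1), 23 °C
Reagents that add atoms: none
Why: Hydrogenolysis of the four benzyl ethers over palladium on carbon, conditions under which aryl methyl ethers, the ketones and the benzylic C2–O bonds of flavanones are normally retained.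

Compound list
1 | 1-(2,6-dihydroxy-4-methoxyphenyl)ethan-1-one | CC(=O)c1c(O)cc(OC)cc1O | starting material
2 | 1-[2-(benzyloxy)-6-hydroxy-4-methoxyphenyl]ethan-1-one | CC(=O)c1c(O)cc(OC)cc1OCc1ccccc1 | intermediate
3 | (E)-1-[2-(benzyloxy)-6-hydroxy-4-methoxyphenyl]-3-(dimethylamino)prop-2-en-1-one (enaminone) | CN(C)/C=C/C(=O)c1c(O)cc(OC)cc1OCc1ccccc1 | intermediate (not isolated)
4 | 5-(benzyloxy)-7-methoxy-4H-chromen-4-one | O=c1ccoc2cc(OC)cc(OCc3ccccc3)c12 | intermediate
5 | (4-methoxyphenyl)boronic acid | COc1ccc(B(O)O)cc1 | starting material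
6 | (2R)-5-(benzyloxy)-7-methoxy-2-(4-methoxyphenyl)chroman-4-one | COc1ccc([C@@H]2Oc3cc(OC)cc(OCc4ccccc4)c3C(=O)C2)cc1 | intermediate
7 | (4R)-4-benzyl-1,3-oxazolidin-2-one | O=C1N[C@H](Cc2ccccc2)CO1 | starting material
8 | (4R)-4-benzyl-3-(bromoacetyl)-1,3-oxazolidin-2-one | BrCC(=O)N1[C@H](Cc2ccccc2)COC1=O | intermediate
9 | (4R)-4-benzyl-3-{[(2R,3S)-5-(benzyloxy)-7-methoxy-2-(4-methoxyphenyl)-4-oxochroman-3-yl]acetyl}-1,3-oxazolidin-2-one | COc1ccc([C@@H]2Oc3cc(OC)cc(OCc4ccccc4)c3C(=O)[C@H]2CC(=O)N2[C@H](Cc3ccccc3)COC2=O)cc1 | intermediate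
10 | 4-(benzyloxy)benzaldehyde | O=Cc1ccc(OCc2ccccc2)cc1 | starting material
11 | (4R)-4-benzyl-3-{(2R,3R)-2-[(2R,3S)-5-(benzyloxy)-7-methoxy-2-(4-methoxyphenyl)-4-oxochroman-3-yl]-3-[4-(benzyloxy)phenyl]-3-hydroxypropanoyl}-1,3-oxazolidin-2-one (syn aldol adduct) | COc1ccc([C@@H]2Oc3cc(OC)cc(OCc4ccccc4)c3C(=O)[C@H]2[C@H]([C@@H](O)c2ccc(OCc3ccccc3)cc2)C(=O)N2[C@H](Cc3ccccc3)COC2=O)cc1 | intermediate
12 | (2R,3R)-2-[(2R,3S)-5-(benzyloxy)-7-methoxy-2-(4-methoxyphenyl)-4-oxochroman-3-yl]-3-[4-(benzyloxy)phenyl]-3-hydroxypropaneperoxoic acid (peroxy acid) | COc1ccc([C@@H]2Oc3cc(OC)cc(OCc4ccccc4)c3C(=O)[C@H]2[C@H]([C@@H](O)c2ccc(OCc3ccccc3)cc2)C(=O)OO)cc1 | intermediate (not isolated)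
13 | (2R,3R)-2-[(2R,3S)-5-(benzyloxy)-7-methoxy-2-(4-methoxyphenyl)-4-oxochroman-3-yl]-3-[4-(benzyloxy)phenyl]-3-hydroxypropanoic acid | COc1ccc([C@@H]2Oc3cc(OC)cc(OCc4ccccc4)c3C(=O)[C@H]2[C@H]([C@@H](O)c2ccc(OCc3ccccc3)cc2)C(=O)O)cc1 | intermediate
14 | (3R,4R)-3-[(2R,3S)-5-(benzyloxy)-7-methoxy-2-(4-methoxyphenyl)-4-oxochroman-3-yl]-4-[4-(benzyloxy)phenyl]oxetan-2-one (cis β-lactone) | COc1ccc([C@@H]2Oc3cc(OC)cc(OCc4ccccc4)c3C(=O)[C@H]2[C@H]5C(=O)O[C@H]5c2ccc(OCc3ccccc3)cc2)cc1 | intermediate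
15 | 3,5-bis(benzyloxy)phenol | Oc1cc(OCc2ccccc2)cc(OCc2ccccc2)c1 | starting material
16 | 3,5-bis(benzyloxy)phenyl isopropylcarbamate | CC(C)NC(=O)Oc1cc(OCc2ccccc2)cc(OCc2ccccc2)c1 | intermediate
17 | 3,5-bis(benzyloxy)phenyl N-(tert-butyldimethylsilyl)-N-isopropylcarbamate (N-silyl carbamate) | CC(C)N(C(=O)Oc1cc(OCc2ccccc2)cc(OCc2ccccc2)c1)[Si](C)(C)C(C)(C)C | intermediate (not isolated)
18 | 3,5-bis(benzyloxy)-2-(trimethylsilyl)phenyl N-(tert-butyldimethylsilyl)-N-isopropylcarbamate (N-silyl C-silyl carbamate) | CC(C)N(C(=O)Oc1cc(OCc2ccccc2)cc(OCc2ccccc2)c1[Si](C)(C)C)[Si](C)(C)C(C)(C)C | intermediate (not isolated)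
19 | 3,5-bis(benzyloxy)-2-(trimethylsilyl)phenyl isopropylcarbamate | CC(C)NC(=O)Oc1cc(OCc2ccccc2)cc(OCc2ccccc2)c1[Si](C)(C)C | intermediate
20 | 3,5-bis(benzyloxy)-2-(trimethylsilyl)phenol (silyl phenol) | Oc1cc(OCc2ccccc2)cc(OCc2ccccc2)c1[Si](C)(C)C | intermediate (not isolated)
21 | 3,5-bis(benzyloxy)-2-(trimethylsilyl)phenyl trifluoromethanesulfonate | C[Si](C)(C)c1c(OCc2ccccc2)cc(OCc2ccccc2)cc1OS(=O)(=O)C(F)(F)F | intermediate
22 | 3,5-bis(benzyloxy)benzyne (aryne) | C1#CC(OCc2ccccc2)=CC(OCc2ccccc2)=C1 | intermediate (not isolated)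
23 | (2R,3S,2'R,3'R)-5,5',7'-tris(benzyloxy)-2'-[4-(benzyloxy)phenyl]-7-methoxy-2-(4-methoxyphenyl)-[3,3'-bichromane]-4,4'-dione (2',3'-cis) | COc1ccc([C@@H]2Oc3cc(OC)cc(OCc4ccccc4)c3C(=O)[C@H]2[C@H]2C(=O)c3c(OCc4ccccc4)cc(OCc4ccccc4)cc3O[C@H]2c2ccc(OCc3ccccc3)cc2)cc1 | intermediate
24 | (2R,3S,2'R,3'S)-5,5',7'-tris(benzyloxy)-2'-[4-(benzyloxy)phenyl]-7-methoxy-2-(4-methoxyphenyl)-[3,3'-bichromane]-4,4'-dione (all-trans) | COc1ccc([C@@H]2Oc3cc(OC)cc(OCc4ccccc4)c3C(=O)[C@H]2[C@@H]2C(=O)c3c(OCc4ccccc4)cc(OCc4ccccc4)cc3O[C@H]2c2ccc(OCc3ccccc3)cc2)cc1 | intermediate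
25 | (2R,3S,2'R,3'S)-5,5',7'-trihydroxy-2'-(4-hydroxyphenyl)-7-methoxy-2-(4-methoxyphenyl)-[3,3'-bichromane]-4,4'-dione (CNP0279849.2) | COc1ccc([C@@H]2Oc3cc(OC)cc(O)c3C(=O)[C@H]2[C@@H]2C(=O)c3c(O)cc(O)cc3O[C@H]2c2ccc(O)cc2)cc1 | target

Total step count: 14. Longest linear sequence: 10 steps (1, 2, 3, 5, 6, 7, 8, 12, 13, 14).

Steps most likely to fail

Step 12. Fluoride may instead attack or ionise the 4-alkoxybenzylic C2'–O bond (alkyl–oxygen cleavage, with loss of C2' configuration). The transient aldolate may undergo retro-aldol cleavage before it meets the aryne. The aryl anion may be protonated by the solvent before acyl capture, and the aryne may oligomerise while the lactone stays closed. The fallback uses known chemistry and an inversion at C2', so it sets out from 6 with the antipodal auxiliary and comes back at 24. Compound 6 is alkylated as in step 5 with the enantiomeric bromoacetyl imide F1 (made from commercial (4S)-4-benzyl-1,3-oxazolidin-2-one and bromoacetyl bromide as in step 4) to give the alkylated imide F2. The Evans syn aldol with 10 then gives the (2S,3S) adduct F3, LiOH/H2O2 the hydroxy acid F4, and PhSO2Cl/pyridine the (3S,4S) cis lactone F5. Cesium 3,5-bis(benzyloxy)phenoxide (from 15, Cs2CO3, DMF, 0 °C) opens this lactone at C4 by SN2 alkyl–oxygen cleavage with inversion, the classical phenoxide opening of β-lactones, to the (2S,3R) aryloxy acid F6. Intramolecular Friedel–Crafts acylation ((CF3CO)2O, CH2Cl2, 0 °C) at either of the two equivalent positions ortho to the aryloxy oxygen then closes ring C of unit B and gives 24 directly (C2' R by inversion, C3' S by retention), so steps 12 and 13 are both replaced.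

Step 5. The flavanone enolate may open by β-elimination of the phenoxide (loss of C2 configuration), may be quenched by proton transfer from the acidic α-bromo imide, or may react at oxygen. The fallback sets out from 6 and comes back at 9. Soft enolisation (Me3SiOTf, Et3N, CH2Cl2, 0 °C) gives the enol silane F7 without a free enolate. Visible-light photoredox alkylation with 8 (Ir(ppy)3, blue LEDs, DMF, 23 °C) adds the electrophilic α-acyl radical from 8 to C3 anti to the C2 aryl group; oxidation and loss of the silyl group then return 9.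

Step 13. Enolisation at C3' may be outrun by retro-oxa-Michael opening of either pyranone ring, which would erode C2 or C2', or the equilibration may stop short if the cis/trans energy gap is small. The fallback sets out from 23 and comes back at 25. Hydrogenolysis as in step 14 gives the 2',3'-cis free phenol F8. This is then equilibrated at C3' under buffered, weakly acidic protic conditions (NaOAc, AcOH, MeOH, 40 °C), where the chelated 5'-hydroxy ketone enolises by acid catalysis and phenoxide expulsion is suppressed, to give 25.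

Further compounds
F1 | step 12 | (4S)-4-benzyl-3-(bromoacetyl)-1,3-oxazolidin-2-one | BrCC(=O)N1[C@@H](Cc2ccccc2)COC1=O
F2 | step 12 | (4S)-4-benzyl-3-{[(2R,3S)-5-(benzyloxy)-7-methoxy-2-(4-methoxyphenyl)-4-oxochroman-3-yl]acetyl}-1,3-oxazolidin-2-one | COc1ccc([C@@H]2Oc3cc(OC)cc(OCc4ccccc4)c3C(=O)[C@H]2CC(=O)N2[C@@H](Cc3ccccc3)COC2=O)cc1
F3 | step 12 | (4S)-4-benzyl-3-{(2S,3S)-2-[(2R,3S)-5-(benzyloxy)-7-methoxy-2-(4-methoxyphenyl)-4-oxochroman-3-yl]-3-[4-(benzyloxy)phenyl]-3-hydroxypropanoyl}-1,3-oxazolidin-2-one | COc1ccc([C@@H]2Oc3cc(OC)cc(OCc4ccccc4)c3C(=O)[C@H]2[C@@H]([C@H](O)c2ccc(OCc3ccccc3)cc2)C(=O)N2[C@@H](Cc3ccccc3)COC2=O)cc1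
F4 | step 12 | (2S,3S)-2-[(2R,3S)-5-(benzyloxy)-7-methoxy-2-(4-methoxyphenyl)-4-oxochroman-3-yl]-3-[4-(benzyloxy)phenyl]-3-hydroxypropanoic acid | COc1ccc([C@@H]2Oc3cc(OC)cc(OCc4ccccc4)c3C(=O)[C@H]2[C@@H]([C@H](O)c2ccc(OCc3ccccc3)cc2)C(=O)O)cc1
F5 | step 12 | (3S,4S)-3-[(2R,3S)-5-(benzyloxy)-7-methoxy-2-(4-methoxyphenyl)-4-oxochroman-3-yl]-4-[4-(benzyloxy)phenyl]oxetan-2-one | COc1ccc([C@@H]2Oc3cc(OC)cc(OCc4ccccc4)c3C(=O)[C@H]2[C@@H]5C(=O)O[C@@H]5c2ccc(OCc3ccccc3)cc2)cc1
F6 | step 12 | (2S,3R)-3-[3,5-bis(benzyloxy)phenoxy]-3-[4-(benzyloxy)phenyl]-2-[(2R,3S)-5-(benzyloxy)-7-methoxy-2-(4-methoxyphenyl)-4-oxochroman-3-yl]propanoic acid | COc1ccc([C@@H]2Oc3cc(OC)cc(OCc4ccccc4)c3C(=O)[C@H]2[C@@H]([C@@H](Oc2cc(OCc3ccccc3)cc(OCc3ccccc3)c2)c2ccc(OCc3ccccc3)cc2)C(=O)O)cc1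
F7 | step 5 | (2R)-5-(benzyloxy)-7-methoxy-2-(4-methoxyphenyl)-4-[(trimethylsilyl)oxy]-2H-chromene | COc1ccc([C@@H]2Oc3cc(OC)cc(OCc4ccccc4)c3C(O[Si](C)(C)C)=C2)cc1
F8 | step 13 | (2R,3S,2'R,3'R)-5,5',7'-trihydroxy-2'-(4-hydroxyphenyl)-7-methoxy-2-(4-methoxyphenyl)-[3,3'-bichromane]-4,4'-dione | COc1ccc([C@@H]2Oc3cc(OC)cc(O)c3C(=O)[C@H]2[C@H]2C(=O)c3c(O)cc(O)cc3O[C@H]2c2ccc(O)cc2)cc1
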